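## Retrosynthetic overview

1. The side chain comes last. The (Z)-γ-ylidene-β-methylbutenolide ring is closed on terminal enyne 16 by Pd/Cu alkynylation and 5-exo-dig lactonization with (Z)-3-iodobut-2-enoic acid. The E-C13=C14 bond comes from syn-methylalumination of a C13≡C14 alkyne.
2. C6–OH is relayed from C4. The equatorial C18 carboxyl lies peri (syn-pentane) to the equatorial H-6α of ring B, so a carboxylate-directed γ-C–H lactonization forms the 18,6α-olide, which is opened near the end.
3. The key disconnection cuts C4–C5, C9–C10 and C8–O in one cationic cascade. The feature used is the contiguous array C4/C5/C10/C9/C8 of the trans-decalin (rings A/B): equatorial C18, axial methyls C19/C20/C17 and equatorial 8α-O. This array is the Stork–Eschenmoser image of an all-E farnesyl chain whose terminal E-methyl is oxidized.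
4. Ring order: oxirane (the only catalytic stereo input), then ring A, ring B and the δ-lactone (all in step 5), then the γ-lactone (step 9), then the butenolide (step 15). The sacrificial 3β-OH is removed by Barton–McCombie deoxygenation.
5. The key-step precursor is the acyclic epoxy diene ester 6, four steps from farnesyl bromide.

Key step: step 5

Remark: labdane numbering is used (C18 = 4α carbon, C19 = 4β methyl, C20 = methyl on C10, C17 = methyl on C8, chain C11 to C16 with C16 the ylidene ring carbon). Compounds 1, 2, 17 and all reagents are taken as commercial.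

## Route

Step 1
Reactants: 1 (2E,6E)-farnesyl bromide; 2 tert-butyl acetate
Product: 3 tert-butyl (4E,8E)-5,9,13-trimethyltetradeca-4,8,12-trienoate (tert-butyl farnesylacetate)
Conditions: LDA, THF, −78 °C; then 1, DMPU, −78 °C to 0 °C
Reagents that add atoms: none
Why: Enolate alkylation (SN2) of the lithium enolate of 2 at the primary allylic bromide adds C12 and C13 and leaves both E alkenes untouched.

Step 2
Reactants: 3 tert-butyl farnesylacetate
Product: 4 tert-butyl (4E,8E,12E)-14-hydroxy-5,9,13-trimethyltetradeca-4,8,12-trienoate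
Conditions: SeO2 (cat.), t-BuOOH, salicylic acid (cat.), CH2Cl2, 0 °C
Reagents that add atoms: tert-butyl hydroperoxide, CC(C)(C)OO
Why: Catalytic SeO2 allylic oxidation (ene reaction, then [2,3]-sigmatropic shift) should attack the least hindered terminal isopropylidene and oxidize its E-methyl, the carbon that becomes C18.

Step 3
Reactants: 4 E-allylic alcohol
Product: 5 tert-butyl (4E,8E)-11-[(2S,3S)-3-(hydroxymethyl)-3-methyloxiran-2-yl]-5,9-dimethylundeca-4,8-dienoate
Conditions: Ti(OiPr)4 (cat.), L-(+)-diethyl tartrate (cat.), t-BuOOH, 4 Å MS, CH2Cl2, −20 °C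
Reagents that add atoms: tert-butyl hydroperoxide, CC(C)(C)OO
Why: Sharpless asymmetric epoxidation touches only the alkene of the allylic alcohol, and L-(+)-tartrate should give the (2S,3S)-oxirane (C3 and C4), the only stereochemical information set by catalysis.

Step 4
Reactants: 5 epoxy alcohol
Product: 6 TBS ether of 5 (acyclic epoxy diene ester)
Conditions: TBSCl, imidazole, DMF, 0 °C to rt
Reagents that add atoms: tert-butyldimethylsilyl chloride, CC(C)(C)[Si](C)(C)Cl
Why: Silylation of the primary alcohol blocks Payne rearrangement and hydroxyl participation in the Lewis acid step without touching the oxirane stereocenters.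

Step 5
Reactants: 6 epoxy diene ester
Product: 7 3β-hydroxy-18-(tert-butyldimethylsilyloxy)ambreinolide (trans-anti-trans tricycle: 4α-CH2OTBS, 4β-Me, H-5α, Me-10β, H-9α, Me-8β, 8α-O–C13(=O) δ-lactone)
Conditions: MeAlCl2 (1.5 equiv), CH2Cl2, −78 °C; aq. NaHCO3
Reagents that add atoms: none
Why: MeAlCl2 binds the oxirane oxygen (helped by the neighbouring silyloxy oxygen) and loosens the tertiary C4–O bond, C5 of the C5=C10 alkene attacks C4 from the rear, C9 of the C8=C9 alkene attacks the developing C10 cation, the ester carbonyl oxygen captures C8, and the tert-butyl group leaves as isobutene. The closest known reaction type is the epoxide-initiated Stork–Eschenmoser cation–olefin polycyclization of oxidosqualene-like epoxy polyenes, also known for Sharpless-derived oxiranes that carry an oxygenated carbon at C4, joined here to the classical carboxyl-terminated closure of farnesylacetic acid to ambreinolide. Ring A closes 6-endo at both the oxirane and the C5=C10 alkene, ring B closes 6-endo-trig on the C8=C9 alkene, and the δ-lactone closes as a six-membered O-capture of the C8 cation anti to the new C9–C10 bond. C3 keeps the oxirane configuration (equatorial 3β-O, removed later), C4 is set by inversion so that the former E-CH2OTBS becomes the equatorial 4α carbon C18 and the former Z-methyl the axial C19, C5 and C10 are set by anti addition across the E-C5=C10 alkene in a chair (H-5α, Me-10β, trans fusion), and C9 and C8 by anti addition across the E-C8=C9 alkene (H-9α, Me-8β, 8α-O). The absolute sense follows from the (S,S)-oxirane, because only one chair–chair fold allows rear-side attack at C4 with the C3–O bond equatorial. The step needs opening at C4 and not at C3, and full propagation instead of hydride shift to a 3-ketone or early proton loss; the tertiary site, the low temperature, the non-basic medium and the built-in six-ring nucleophile should secure this.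

Step 6
Reactants: 7 hydroxy lactone
Product: 8 3β-O-(imidazol-1-ylthiocarbonyl) derivative of 7
Conditions: 1,1'-thiocarbonyldiimidazole, DMAP (cat.), ClCH2CH2Cl, reflux
Reagents that add atoms: 1,1'-thiocarbonyldiimidazole, S=C(n1ccnc1)n1ccnc1
Why: Neutral thioacylation of the only free hydroxyl prepares the Barton–McCombie deoxygenation and avoids enolizing the δ-lactone.

Step 7
Reactants: 8 thiocarbonylimidazolide
Product: 9 18-(tert-butyldimethylsilyloxy)ambreinolide (C3 now CH2)
Conditions: Bu3SnH, AIBN (cat.), toluene, 110 °C
Reagents that add atoms: none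
Why: Barton–McCombie radical deoxygenation removes the sacrificial 3β-oxygen through a secondary C3 radical that has no β-leaving group, so no other stereocenter is touched.

Step 8
Reactants: 9 silyl ether lactone
Product: 10 ambreinolide-18-oic acid (4α-COOH, 4β-Me)
Conditions: Jones reagent (CrO3, H2SO4, H2O), acetone, 0 °C to rt
Reagents that add atoms: water, O
Why: Jones oxidation cleaves the primary silyl ether in the acidic medium and takes the neopentyl alcohol through the aldehyde hydrate to the acid, while the δ-lactone and the quaternary C4 are inert.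

Step 9
Reactants: 10 acid lactone
Product: 11 bis-lactone (18,6α-olide and 13,8α-olide)
Conditions: Mn(TIPS-pdp)(OTf)2 (1–2 mol %) as the single enantiomer matched to 10, aq. H2O2 (slow addition), (CF3)2CHOH, 0 °C
Reagents that add atoms: none
Why: In this carboxylic-acid-directed Mn-oxo γ-C(sp3)–H lactonization (1,7-HAT, then carboxylate rebound) the metal-bound equatorial C18 carboxylate reaches only the peri equatorial H-6α, and only a 6α-oxygen can close the five-membered ring, which sets C6.

Step 10
Reactants: 11 bis-lactone
Product: 12 C13 lactol (anomeric mixture) with the 18,6α-olide intact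
Conditions: DIBAL-H (1.05 equiv), CH2Cl2, −78 °C; Rochelle salt
Reagents that add atoms: none
Why: Partial lactone reduction should choose the δ-lactone carbonyl flanked by CH2 over the γ-lactone carbonyl, which is shielded by the quaternary C4 and its axial methyl.

Step 11
Reactants: 12 lactol
Product: 13 8α-hydroxy C13≡C14 terminal alkyne 18,6α-olide
Conditions: dimethyl (1-diazo-2-oxopropyl)phosphonate, K2CO3, MeOH, 0 °C to rt
Reagents that add atoms: dimethyl (1-diazo-2-oxopropyl)phosphonate, COP(=O)(OC)C(=[N+]=[N-])C(C)=O
Why: Ohira–Bestmann (Seyferth–Gilbert) homologation of the open hydroxy-aldehyde form of the lactol adds C14 and frees the tertiary 8α-OH without touching a stereocenter.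

Step 12
Reactants: 13 alkynol lactone
Product: 15 (13E)-trimethylsilyl enyne 18,6α-olide, via alkenylalane 14 (not isolated)
Conditions: Me3Al (3.5 equiv), Cp2ZrCl2 (0.3 equiv), CH2Cl2, 0 °C to rt; excess Me3Al evaporated; then BrC≡CSiMe3, Pd(PPh3)4 (5 mol %), ZnCl2 (cat.), THF, rt
Reagents that add atoms: trimethylaluminium, C[Al](C)C; (bromoethynyl)trimethylsilane, C[Si](C)(C)C#CBr
Why: Zr-catalysed syn-methylalumination places the methyl on C13 and aluminium on C14, and the Negishi cross-coupling proceeds with retention, so the E-C13=C14 bond is set by the carbometalation.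

Step 13
Reactants: 15 silyl enyne lactone
Product: 16 (13E)-6α,8α-dihydroxy terminal enyne 18-oic acid
Conditions: KOH, MeOH–H2O, 50 °C; then 1 M HCl to pH 4, 0 °C
Reagents that add atoms: potassium hydroxide, [K+].[OH-]
Why: One saponification opens the strained trans-bridged γ-lactone by acyl–oxygen cleavage (C6 configuration retained) and removes the alkynyl silane, done before the base-sensitive butenolide exists.

Step 14
Reactants: 17 2-butynoic acid
Product: 18 (Z)-3-iodobut-2-enoic acid
Conditions: NaI, AcOH, 115 °C
Reagents that add atoms: sodium iodide, [Na+].[I-]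
Why: Conjugate anti-hydroiodination of the ynoic acid should place iodine cis to the carboxyl group, as the later lactonization requires.

Step 15
Reactants: 16 enyne dihydroxy acid; 18 (Z)-3-iodobut-2-enoic acid
Product: 20 target CNP0145461.1, via dienynoic acid 19 (not isolated)
Conditions: Pd(PPh3)4 (5 mol %), CuI (5 mol %), Et3N, MeCN, rt
Reagents that add atoms: none
Why: Sonogashira coupling gives the (Z)-2-en-4-ynoic acid, whose cis carboxylate adds 5-exo-dig and anti across the metal-activated alkyne, so the butenolide forms with the Z-C15=C16 bond while the distant C18 acid and both hydroxyls stay spectators.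

## Compound list

1 | (2E,6E)-farnesyl bromide | CC(C)=CCC/C(C)=C/CC/C(C)=C/CBr | starting material
2 | tert-butyl acetate | CC(=O)OC(C)(C)C | starting material
3 | tert-butyl (4E,8E)-5,9,13-trimethyltetradeca-4,8,12-trienoate | CC(C)(C)OC(=O)CC/C=C(\C)CC/C=C(\C)CCC=C(C)C | intermediate
4 | tert-butyl (4E,8E,12E)-14-hydroxy-5,9,13-trimethyltetradeca-4,8,12-trienoate | CC(C)(C)OC(=O)CC/C=C(\C)CC/C=C(\C)CC/C=C(\C)CO | intermediate
5 | tert-butyl (4E,8E)-11-[(2S,3S)-3-(hydroxymethyl)-3-methyloxiran-2-yl]-5,9-dimethylundeca-4,8-dienoate | CC(C)(C)OC(=O)CC/C=C(\C)CC/C=C(\C)CC[C@@H]1O[C@@]1(C)CO | intermediate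
6 | TBS ether of 5 | CC(C)(C)OC(=O)CC/C=C(\C)CC/C=C(\C)CC[C@@H]1O[C@@]1(C)CO[Si](C)(C)C(C)(C)C | intermediate
7 | 3β-hydroxy-18-(TBS-oxy)ambreinolide | O=C1CC[C@@H]2[C@@]3(C)CC[C@H](O)[C@@](C)(CO[Si](C)(C)C(C)(C)C)[C@@H]3CC[C@@]2(C)O1 | intermediate
8 | 3β-O-(imidazol-1-ylthiocarbonyl)-18-(TBS-oxy)ambreinolide | O=C1CC[C@@H]2[C@@]3(C)CC[C@H](OC(=S)n4ccnc4)[C@@](C)(CO[Si](C)(C)C(C)(C)C)[C@@H]3CC[C@@]2(C)O1 | intermediate
9 | 18-(TBS-oxy)ambreinolide | O=C1CC[C@@H]2[C@@]3(C)CCC[C@@](C)(CO[Si](C)(C)C(C)(C)C)[C@@H]3CC[C@@]2(C)O1 | intermediate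
10 | ambreinolide-18-oic acid (4α-COOH) | O=C1CC[C@@H]2[C@@]3(C)CCC[C@@](C)(C(=O)O)[C@@H]3CC[C@@]2(C)O1 | intermediate
11 | bis-lactone (18,6α-olide and 13,8α-olide) | O=C1CC[C@@H]2[C@@]3(C)CCC[C@@]4(C)C(=O)O[C@H]([C@H]34)C[C@@]2(C)O1 | intermediate
12 | C13 lactol of 11 (anomeric mixture) | OC1CC[C@@H]2[C@@]3(C)CCC[C@@]4(C)C(=O)O[C@H]([C@H]34)C[C@@]2(C)O1 | intermediate
13 | 8α-hydroxy C13≡C14 alkyne 18,6α-olide | C#CCC[C@@H]1[C@@]2(C)CCC[C@@]3(C)C(=O)O[C@H]([C@H]23)C[C@@]1(C)O | intermediate
14 | (E)-C14 dimethylalane, 8-O-dimethylaluminium alkoxide | C[Al](C)/C=C(\C)CC[C@@H]1[C@@]2(C)CCC[C@@]3(C)C(=O)O[C@H]([C@H]23)C[C@@]1(C)O[Al](C)C | intermediate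
15 | (13E)-trimethylsilyl enyne 18,6α-olide, 8α-OH | C[Si](C)(C)C#C/C=C(\C)CC[C@@H]1[C@@]2(C)CCC[C@@]3(C)C(=O)O[C@H]([C@H]23)C[C@@]1(C)O | intermediate
16 | (13E)-6α,8α-dihydroxy terminal enyne 18-oic acid | C#C/C=C(\C)CC[C@@H]1[C@@]2(C)CCC[C@@](C)(C(=O)O)[C@@H]2[C@@H](O)C[C@@]1(C)O | intermediate
17 | 2-butynoic acid | CC#CC(=O)O | starting material
18 | (Z)-3-iodobut-2-enoic acid | C/C(I)=C/C(=O)O | intermediate
19 | (2Z,6E)-dien-4-ynoic acid coupled to the decalin diol acid | OC(=O)/C=C(/C)C#C/C=C(\C)CC[C@@H]1[C@@]2(C)CCC[C@@](C)(C(=O)O)[C@@H]2[C@@H](O)C[C@@]1(C)O | intermediate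
20 | CNP0145461.1 | CC1=CC(=O)O/C1=C\C=C(/C)CC[C@@H]1[C@@]2(C)CCC[C@@](C)(C(=O)O)[C@@H]2[C@@H](O)C[C@@]1(C)O | target

## Step count and risks

Total step count: 15. Longest linear sequence: 14 (steps 1–13 and 15).

**Step 5.** The cascade may be diverted by a hydride shift at the activated oxirane, by proton loss after ring A, or by participation of the silyloxy group. The fallback sets out from 6 and replaces the cationic cascade by a radical one.
- Cp2TiCl (from Cp2TiCl2, Mn and collidine hydrochloride) opens the oxirane homolytically at C4.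
- A 6-endo/6-endo radical bicyclization ended by hydrogen loss should give the bicyclic 8(17)-exomethylene 3β-hydroxy tert-butyl ester F1. C4 is then set by the chair with the larger CH2OTBS equatorial.
- Catalytic TfOH in CH2Cl2 at low temperature protonates the exocyclic alkene, and the ester closes on C8, which comes back to the route at 7.

**Step 9.** Undirected oxidation of ring A methylenes, or stalling of the catalyst, may compete with the directed hydrogen abstraction. The fallback sets out from 10 and uses a nitrogen-centred radical in a Hofmann–Löffler–Freytag type relay.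
- The acid is activated and treated with ammonia to give the primary 18-carboxamide F2.
- PhI(OAc)2 and I2 under visible light form the N-iodoamide, whose amidyl radical abstracts H-6α by 1,5-HAT.
- The C6 iodide is displaced by the amide oxygen to give the 18,6α-iminolactone F3.
- Aqueous acid hydrolysis comes back to the route at 11.

**Step 12.** Attack of Me3Al on the lactone, slow carbometalation of the aluminium alkoxide, or methyl transfer and homocoupling in the coupling may erode the one-pot sequence. The fallback sets out from 11 and builds the alkene by olefination, bypassing 12 to 14.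
- One equivalent of MeLi at −78 °C opens the unhindered δ-lactone to the 8α-hydroxy 13-methyl ketone F4.
- Horner–Wadsworth–Emmons reaction with lithiated diethyl [3-(trimethylsilyl)prop-2-yn-1-yl]phosphonate, followed by separation of the Z isomer, comes back to the route at 15.

## Further compounds

F1 | step 5 | tert-butyl 3-[3β-hydroxy-18-(TBS-oxy)-8(17)-exomethylene decalin-9-yl]propanoate | CC(C)(C)OC(=O)CC[C@@H]1[C@@]2(C)CC[C@H](O)[C@@](C)(CO[Si](C)(C)C(C)(C)C)[C@@H]2CCC1=C
F2 | step 9 | ambreinolide-18-carboxamide | O=C1CC[C@@H]2[C@@]3(C)CCC[C@@](C)(C(N)=O)[C@@H]3CC[C@@]2(C)O1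
F3 | step 9 | 18,6α-iminolactone of the 13,8α-olide | O=C1CC[C@@H]2[C@@]3(C)CCC[C@@]4(C)C(=N)O[C@H]([C@H]34)C[C@@]2(C)O1
F4 | step 12 | 8α-hydroxy 13-methyl ketone 18,6α-olide | CC(=O)CC[C@@H]1[C@@]2(C)CCC[C@@]3(C)C(=O)O[C@H]([C@H]23)C[C@@]1(C)O
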